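The route closes the cyclohexane ring A late, at the bond between its quaternary gem-dimethyl carbon C3 and the bromine-bearing carbon C4. The acyclic precursor already holds the bromo-oxane ring B, made from (S)-linalool, and the C1 and C2 stereocentres (Sharpless epoxidation, cuprate opening); it ends in an isopropenyl group and a nitrile. Iron-hydride hydrogen-atom transfer turns the isopropenyl group into the C3 tertiary radical, creating the second methyl, and 6-exo attack on the nitrile delivers ring A as the C4 ketone. The step exploits the fact that C3 of ring A is quaternary with two methyls and adjoins the heteroatom-bearing C4. Reduction and Appel inversion then give the equatorial bromide.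

Key step: step 12

Remark on atom labels: ring A is the cyclohexane, numbered as in the target whatever the name of an intermediate: C1 (C(CH3)OH), C2 (CH carrying the linker), C3 (C(CH3)2), C4 (CHBr), C5, C6. Ring B is the oxane: O1, C2 (C(CH3) carrying the linker), C3 (CHBr), C4, C5, C6 (C(CH3)(ethenyl)). The linker is C1' (on ring B) and C2' (on ring A).

Assumption: (S)-(+)-linalool (coriandrol) is taken as a commercial chiral-pool material of high enantiomeric purity.

Step 1
Reactants: 1 (S)-(+)-linalool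
Product: 2 (2E,6S)-2,6-dimethylocta-2,7-diene-1,6-diol
Conditions: SeO2 (cat.), t-BuOOH, salicylic acid (cat.), CH2Cl2, rt
Reagents that add atoms: tert-butyl hydroperoxide CC(C)(C)OO
Why: Riley-type allylic oxidation with catalytic SeO2 (ene reaction followed by [2,3]-sigmatropic shift) should hydroxylate the (E)-methyl group of the trisubstituted alkene selectively, leaving the vinyl carbinol and its stereocentre untouched.

Step 2
Reactants: 2 (2E,6S)-2,6-dimethylocta-2,7-diene-1,6-diol
Product: 3 (3S,6E)-8-bromo-3,7-dimethylocta-1,6-dien-3-ol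
Conditions: CBr4, PPh3, CH2Cl2, −30 °C
Reagents that add atoms: carbon tetrabromide BrC(Br)(Br)Br
Why: The Appel reaction should convert the primary allylic alcohol to the bromide by SN2 displacement with the (E)-geometry retained, the hindered tertiary alcohol reacting far more slowly at low temperature.

Step 3
Reactants: 3 (3S,6E)-8-bromo-3,7-dimethylocta-1,6-dien-3-ol; 4 acetonitrile
Product: 5 (4E,8S)-8-hydroxy-4,8-dimethyldeca-4,9-dienenitrile
Conditions: 4, n-BuLi, THF, −78 °C; then 3, −78 → −20 °C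
Reagents that add atoms: acetonitrile (4) CC#N
Why: SN2 alkylation of LiCH2CN (used in excess, one equivalent being consumed by the hydroxyl group) by the primary allylic bromide adds linker carbon C2' and the carbon that becomes C2 of ring A without touching the alkene geometry.

Step 4
Reactants: 5 (4E,8S)-8-hydroxy-4,8-dimethyldeca-4,9-dienenitrile
Product: 6 3-[(2S,3R,6S)-3-bromo-6-ethenyl-2,6-dimethyloxan-2-yl]propanenitrile
Conditions: TBCO (2,4,4,6-tetrabromocyclohexa-2,5-dien-1-one), MeNO2, 0 °C → rt, dark; chromatography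
Reagents that add atoms: 2,4,4,6-tetrabromocyclohexa-2,5-dien-1-one O=C1C(Br)=CC(Br)(Br)C=C1Br
Why: Bromoetherification, in which bromonium transfer to the trisubstituted alkene and Markovnikov 6-endo capture by the tertiary hydroxyl close ring B, fixes the C2/C3 relationship by anti addition across the (E)-alkene, but the remote C6 centre does not bias the alkene face, so 6 is expected together with its (2R,3S,6S) diastereomer and 5-exo oxolane isomers and is isolated by chromatography at this early, inexpensive stage.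

Step 5
Reactants: 6 3-[(2S,3R,6S)-3-bromo-6-ethenyl-2,6-dimethyloxan-2-yl]propanenitrile
Product: 8 3-[(2S,3R,6S)-3-bromo-6-ethenyl-2,6-dimethyloxan-2-yl]propanal, via aldimine 7 (not isolated)
Conditions: i-Bu2AlH, CH2Cl2, −78 °C; then aq. AcOH
Reagents that add atoms: water O
Why: Partial reduction of the nitrile with i-Bu2AlH stops at the N-aluminated aldimine, which is hydrolysed to the aldehyde on work-up, the secondary bromide and the vinyl group being inert to the hydride at −78 °C.

Step 6
Reactants: 8 3-[(2S,3R,6S)-3-bromo-6-ethenyl-2,6-dimethyloxan-2-yl]propanal; 9 ethyl 2-[bis(2,2,2-trifluoroethoxy)phosphoryl]propanoate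
Product: 10 ethyl (2Z)-5-[(2S,3R,6S)-3-bromo-6-ethenyl-2,6-dimethyloxan-2-yl]-2-methylpent-2-enoate
Conditions: 9, KN(SiMe3)2, 18-crown-6, THF, −78 °C
Reagents that add atoms: ethyl 2-[bis(2,2,2-trifluoroethoxy)phosphoryl]propanoate (9) CCOC(=O)C(C)P(=O)(OCC(F)(F)F)OCC(F)(F)F
Why: In the Still–Gennari olefination the electron-poor phosphonate with a dissociated potassium counter-ion eliminates fast from the kinetic adduct and should give the (Z)-2-methyl enoate, the geometry that later becomes the cis relationship of the C1 hydroxyl and the C2 side chain of ring A.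

Step 7
Reactants: 10 ethyl (2Z)-5-[(2S,3R,6S)-3-bromo-6-ethenyl-2,6-dimethyloxan-2-yl]-2-methylpent-2-enoate
Product: 11 (2Z)-5-[(2S,3R,6S)-3-bromo-6-ethenyl-2,6-dimethyloxan-2-yl]-2-methylpent-2-en-1-ol
Conditions: i-Bu2AlH, CH2Cl2, −78 °C
Reagents that add atoms: none
Why: 1,2-Reduction of the enoate with i-Bu2AlH should give the allylic alcohol needed to direct the epoxidation, without change of alkene geometry.

Step 8
Reactants: 11 (2Z)-5-[(2S,3R,6S)-3-bromo-6-ethenyl-2,6-dimethyloxan-2-yl]-2-methylpent-2-en-1-ol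
Product: 12 [(2S,3R)-3-{2-[(2S,3R,6S)-3-bromo-6-ethenyl-2,6-dimethyloxan-2-yl]ethyl}-2-methyloxiran-2-yl]methanol
Conditions: Ti(OiPr)4 (cat.), L-(+)-diethyl tartrate (cat.), t-BuOOH, 4 Å molecular sieves, CH2Cl2, −20 °C
Reagents that add atoms: tert-butyl hydroperoxide CC(C)(C)OO
Why: In the Sharpless asymmetric epoxidation the titanium–L-(+)-tartrate catalyst selects the alkene face of the allylic alcohol under reagent control, setting the quaternary carbon that becomes C1 of ring A and the configuration at the neighbouring carbon that step 9 inverts, while the isolated vinyl group is not epoxidised.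

Step 9
Reactants: 12 [(2S,3R)-3-{2-[(2S,3R,6S)-3-bromo-6-ethenyl-2,6-dimethyloxan-2-yl]ethyl}-2-methyloxiran-2-yl]methanol; 13 isopropenylmagnesium bromide
Product: 14 (2R,3R)-5-[(2S,3R,6S)-3-bromo-6-ethenyl-2,6-dimethyloxan-2-yl]-2-methyl-3-(prop-1-en-2-yl)pentane-1,2-diol
Conditions: 13, CuI (10 mol%), THF/Et2O, −30 → 0 °C
Reagents that add atoms: isopropenylmagnesium bromide (13) C=C(C)[Mg]Br
Why: Copper-catalysed Grignard opening of the 2,3-epoxy alcohol by SN2 attack at the only accessible (secondary) epoxide carbon, with inversion, sets C2 of ring A and installs the isopropenyl group whose central carbon becomes C3.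

Step 10
Reactants: 14 (2R,3R)-5-[(2S,3R,6S)-3-bromo-6-ethenyl-2,6-dimethyloxan-2-yl]-2-methyl-3-(prop-1-en-2-yl)pentane-1,2-diol
Product: 16 (2R)-2-{(3R)-5-[(2S,3R,6S)-3-bromo-6-ethenyl-2,6-dimethyloxan-2-yl]-2-methylpent-1-en-3-yl}-2-methyloxirane, via primary tosylate 15 (not isolated)
Conditions: NaH, N-tosylimidazole, THF, 0 °C → rt
Reagents that add atoms: none
Why: One-pot selective sulfonylation of the primary alkoxide followed by intramolecular Williamson displacement by the tertiary alkoxide should give the 2,2-disubstituted oxirane with the C1 configuration intact, since its C–O bond is not broken.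

Step 11
Reactants: 16 (2R)-2-{(3R)-5-[(2S,3R,6S)-3-bromo-6-ethenyl-2,6-dimethyloxan-2-yl]-2-methylpent-1-en-3-yl}-2-methyloxirane; 4 acetonitrile
Product: 18 (4S,5R)-7-[(2S,3R,6S)-3-bromo-6-ethenyl-2,6-dimethyloxan-2-yl]-4-methyl-5-(prop-1-en-2-yl)-4-[(triethylsilyl)oxy]heptanenitrile, via lithium alkoxide 17 (not isolated)
Conditions: 4, n-BuLi, THF, −78 °C; then 16, −78 → −20 °C; then Et3SiOTf, −78 → 0 °C
Reagents that add atoms: acetonitrile (4) CC#N; triethylsilyl trifluoromethanesulfonate CC[Si](CC)(CC)OS(=O)(=O)C(F)(F)F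
Why: SN2 opening of the oxirane at its CH2 terminus by LiCH2CN adds C5 and the nitrile carbon C4, and silylation of the resulting tertiary lithium alkoxide in the same flask blocks iminolactone formation and protects the C1 oxygen for steps 12 to 14.

Step 12
Reactants: 18 (4S,5R)-7-[(2S,3R,6S)-3-bromo-6-ethenyl-2,6-dimethyloxan-2-yl]-4-methyl-5-(prop-1-en-2-yl)-4-[(triethylsilyl)oxy]heptanenitrile
Product: 20 (3R,4S)-3-{2-[(2S,3R,6S)-3-bromo-6-ethenyl-2,6-dimethyloxan-2-yl]ethyl}-2,2,4-trimethyl-4-[(triethylsilyl)oxy]cyclohexan-1-one, via ketimine 19 (not isolated)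
Conditions: Fe(acac)3 (30 mol%), PhSiH3, EtOH, 60 °C; then aq. AcOH, THF, rt
Reagents that add atoms: water O
Why: Fe(acac)3 and PhSiH3 in ethanol form an iron hydride that transfers a hydrogen atom to the CH2 terminus of the isopropenyl group (Markovnikov-selective), which creates the second methyl group on C3 and a tertiary radical at C3; this radical adds to the nitrile carbon C4, the iminyl radical is reduced to ketimine 19, and mild aqueous acid hydrolyses 19 to ketone 20. The closest known reaction type is the hydrogen-atom-transfer-initiated (Mukaiyama-type) radical cyclisation of alkenyl nitriles and alkenyl ketones under Fe(acac)3/PhSiH3. Ring A is closed in the 6-exo-dig mode, the tether holding exactly four atoms between the radical carbon and the nitrile carbon. No stereocentre is created (C3 carries two methyl groups and C4 is trigonal), and C1 and C2, set in steps 8 and 9, are not affected, C2 not being α to the new ketone. The step needs chemoselective hydrogen-atom transfer to the 1,1-disubstituted alkene in the presence of the vinyl group of ring B, which should be secured by the much slower transfer to a monosubstituted, neopentylic alkene that would give only a secondary radical; secondary alkyl bromides, silyl ethers and cyclic ethers are known to survive these neutral conditions.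

Step 13
Reactants: 20 (3R,4S)-3-{2-[(2S,3R,6S)-3-bromo-6-ethenyl-2,6-dimethyloxan-2-yl]ethyl}-2,2,4-trimethyl-4-[(triethylsilyl)oxy]cyclohexan-1-one
Product: 21 (1S,3R,4S)-3-{2-[(2S,3R,6S)-3-bromo-6-ethenyl-2,6-dimethyloxan-2-yl]ethyl}-2,2,4-trimethyl-4-[(triethylsilyl)oxy]cyclohexan-1-ol
Conditions: LiBH(s-Bu)3 (L-Selectride), THF, −78 °C
Reagents that add atoms: none
Why: Reduction with the bulky LiBH(s-Bu)3 should occur from the equatorial direction of the chair that keeps the C2 side chain equatorial, as is known for 2,2-dimethylcyclohexanones, and give the axial C4 alcohol trans to the side chain.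

Step 14
Reactants: 21 (1S,3R,4S)-3-{2-[(2S,3R,6S)-3-bromo-6-ethenyl-2,6-dimethyloxan-2-yl]ethyl}-2,2,4-trimethyl-4-[(triethylsilyl)oxy]cyclohexan-1-ol
Product: 22 {[(1S,2R,4R)-4-bromo-2-{2-[(2S,3R,6S)-3-bromo-6-ethenyl-2,6-dimethyloxan-2-yl]ethyl}-1,3,3-trimethylcyclohexyl]oxy}triethylsilane
Conditions: CBr4, PPh3, pyridine, toluene, 60 °C
Reagents that add atoms: carbon tetrabromide BrC(Br)(Br)Br
Why: In the Appel reaction bromide displaces the axial oxyphosphonium group by SN2 with inversion, a transformation known for hindered axial alcohols next to a gem-dimethyl carbon, to give the equatorial (4R) bromide cis to the C2 side chain, the silyl ether preventing transannular attack by the C1 oxygen.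

Step 15
Reactants: 22 {[(1S,2R,4R)-4-bromo-2-{2-[(2S,3R,6S)-3-bromo-6-ethenyl-2,6-dimethyloxan-2-yl]ethyl}-1,3,3-trimethylcyclohexyl]oxy}triethylsilane
Product: 23 (1S,2R,4R)-4-bromo-2-{2-[(2S,3R,6S)-3-bromo-6-ethenyl-2,6-dimethyloxan-2-yl]ethyl}-1,3,3-trimethylcyclohexan-1-ol (CNP0244533.1)
Conditions: Bu4NF, AcOH, THF, 0 °C → rt
Reagents that add atoms: none
Why: Fluoride-mediated cleavage of the tertiary triethylsilyl ether under acetic acid buffering, which avoids base-induced elimination of the two secondary bromides, should release the tertiary alcohol of the target.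

Compound list

1 | (S)-(+)-linalool, (3S)-3,7-dimethylocta-1,6-dien-3-ol | C=C[C@@](C)(O)CCC=C(C)C | starting material
2 | (2E,6S)-2,6-dimethylocta-2,7-diene-1,6-diol | C=C[C@@](C)(O)CC/C=C(\C)CO | intermediate
3 | (3S,6E)-8-bromo-3,7-dimethylocta-1,6-dien-3-ol | C=C[C@@](C)(O)CC/C=C(\C)CBr | intermediate
4 | acetonitrile | CC#N | starting material
5 | (4E,8S)-8-hydroxy-4,8-dimethyldeca-4,9-dienenitrile | C=C[C@@](C)(O)CC/C=C(\C)CCC#N | intermediate
6 | 3-[(2S,3R,6S)-3-bromo-6-ethenyl-2,6-dimethyloxan-2-yl]propanenitrile | C=C[C@]1(C)CC[C@@H](Br)[C@](C)(CCC#N)O1 | intermediate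
7 | 3-[(2S,3R,6S)-3-bromo-6-ethenyl-2,6-dimethyloxan-2-yl]propan-1-imine (aldimine, formed in the flask) | C=C[C@]1(C)CC[C@@H](Br)[C@](C)(CCC=N)O1 | intermediate
8 | 3-[(2S,3R,6S)-3-bromo-6-ethenyl-2,6-dimethyloxan-2-yl]propanal | C=C[C@]1(C)CC[C@@H](Br)[C@](C)(CCC=O)O1 | intermediate
9 | ethyl 2-[bis(2,2,2-trifluoroethoxy)phosphoryl]propanoate | CCOC(=O)C(C)P(=O)(OCC(F)(F)F)OCC(F)(F)F | starting material
10 | ethyl (2Z)-5-[(2S,3R,6S)-3-bromo-6-ethenyl-2,6-dimethyloxan-2-yl]-2-methylpent-2-enoate | C=C[C@]1(C)CC[C@@H](Br)[C@](C)(CC/C=C(/C)C(=O)OCC)O1 | intermediate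
11 | (2Z)-5-[(2S,3R,6S)-3-bromo-6-ethenyl-2,6-dimethyloxan-2-yl]-2-methylpent-2-en-1-ol | C=C[C@]1(C)CC[C@@H](Br)[C@](C)(CC/C=C(/C)CO)O1 | intermediate
12 | [(2S,3R)-3-{2-[(2S,3R,6S)-3-bromo-6-ethenyl-2,6-dimethyloxan-2-yl]ethyl}-2-methyloxiran-2-yl]methanol | C=C[C@]1(C)CC[C@@H](Br)[C@](C)(CC[C@H]2O[C@@]2(C)CO)O1 | intermediate
13 | isopropenylmagnesium bromide (prop-1-en-2-ylmagnesium bromide) | C=C(C)[Mg]Br | starting material
14 | (2R,3R)-5-[(2S,3R,6S)-3-bromo-6-ethenyl-2,6-dimethyloxan-2-yl]-2-methyl-3-(prop-1-en-2-yl)pentane-1,2-diol | C=C[C@]1(C)CC[C@@H](Br)[C@](C)(CC[C@H](C(C)=C)[C@@](C)(O)CO)O1 | intermediate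
15 | (2R,3R)-5-[(2S,3R,6S)-3-bromo-6-ethenyl-2,6-dimethyloxan-2-yl]-2-hydroxy-2-methyl-3-(prop-1-en-2-yl)pentyl 4-methylbenzenesulfonate (primary tosylate, formed in the flask) | C=C[C@]1(C)CC[C@@H](Br)[C@](C)(CC[C@H](C(C)=C)[C@@](C)(O)COS(=O)(=O)c2ccc(C)cc2)O1 | intermediate
16 | (2R)-2-{(3R)-5-[(2S,3R,6S)-3-bromo-6-ethenyl-2,6-dimethyloxan-2-yl]-2-methylpent-1-en-3-yl}-2-methyloxirane | C=C[C@]1(C)CC[C@@H](Br)[C@](C)(CC[C@H](C(C)=C)[C@]2(C)CO2)O1 | intermediate
17 | lithium alkoxide of (4S,5R)-7-[(2S,3R,6S)-3-bromo-6-ethenyl-2,6-dimethyloxan-2-yl]-4-hydroxy-4-methyl-5-(prop-1-en-2-yl)heptanenitrile (formed in the flask) | C=C[C@]1(C)CC[C@@H](Br)[C@](C)(CC[C@H](C(C)=C)[C@@](C)([O-])CCC#N)O1.[Li+] | intermediate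
18 | (4S,5R)-7-[(2S,3R,6S)-3-bromo-6-ethenyl-2,6-dimethyloxan-2-yl]-4-methyl-5-(prop-1-en-2-yl)-4-[(triethylsilyl)oxy]heptanenitrile | C=C[C@]1(C)CC[C@@H](Br)[C@](C)(CC[C@H](C(C)=C)[C@@](C)(O[Si](CC)(CC)CC)CCC#N)O1 | intermediate
19 | (3R,4S)-3-{2-[(2S,3R,6S)-3-bromo-6-ethenyl-2,6-dimethyloxan-2-yl]ethyl}-2,2,4-trimethyl-4-[(triethylsilyl)oxy]cyclohexan-1-imine (ketimine, formed in the flask) | C=C[C@]1(C)CC[C@@H](Br)[C@](C)(CC[C@@H]2C(C)(C)C(=N)CC[C@]2(C)O[Si](CC)(CC)CC)O1 | intermediate
20 | (3R,4S)-3-{2-[(2S,3R,6S)-3-bromo-6-ethenyl-2,6-dimethyloxan-2-yl]ethyl}-2,2,4-trimethyl-4-[(triethylsilyl)oxy]cyclohexan-1-one | C=C[C@]1(C)CC[C@@H](Br)[C@](C)(CC[C@@H]2C(C)(C)C(=O)CC[C@]2(C)O[Si](CC)(CC)CC)O1 | intermediate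
21 | (1S,3R,4S)-3-{2-[(2S,3R,6S)-3-bromo-6-ethenyl-2,6-dimethyloxan-2-yl]ethyl}-2,2,4-trimethyl-4-[(triethylsilyl)oxy]cyclohexan-1-ol | C=C[C@]1(C)CC[C@@H](Br)[C@](C)(CC[C@@H]2C(C)(C)[C@@H](O)CC[C@]2(C)O[Si](CC)(CC)CC)O1 | intermediate
22 | {[(1S,2R,4R)-4-bromo-2-{2-[(2S,3R,6S)-3-bromo-6-ethenyl-2,6-dimethyloxan-2-yl]ethyl}-1,3,3-trimethylcyclohexyl]oxy}triethylsilane | C=C[C@]1(C)CC[C@@H](Br)[C@](C)(CC[C@@H]2C(C)(C)[C@H](Br)CC[C@]2(C)O[Si](CC)(CC)CC)O1 | intermediate
23 | (1S,2R,4R)-4-bromo-2-{2-[(2S,3R,6S)-3-bromo-6-ethenyl-2,6-dimethyloxan-2-yl]ethyl}-1,3,3-trimethylcyclohexan-1-ol (CNP0244533.1) | C=C[C@]1(C)CC[C@@H](Br)[C@](C)(CC[C@@H]2C(C)(C)[C@H](Br)CC[C@]2(C)O)O1 | target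

Total step count: 15. Longest linear sequence: 15 steps (fully linear from 1).

Steps most likely to fail

Step 12. The 6-exo-dig addition of the tertiary radical to the nitrile is slow and reversible, so premature reduction of the radical (net hydrogenation of the isopropenyl group) or hydrogen-atom transfer to the vinyl group of ring B may win. The fallback sets out from 18 and changes the radical acceptor. The nitrile is reduced (i-Bu2AlH, CH2Cl2, −78 °C, then aq. AcOH) to (4S,5R)-7-[(2S,3R,6S)-3-bromo-6-ethenyl-2,6-dimethyloxan-2-yl]-4-methyl-5-(prop-1-en-2-yl)-4-[(triethylsilyl)oxy]heptanal F1. Fe(acac)3 and PhSiH3 in ethanol then close ring A onto the aldehyde, a much faster acceptor in the known hydrogen-atom-transfer alkene–carbonyl cyclisation, which should give (3R,4S)-3-{2-[(2S,3R,6S)-3-bromo-6-ethenyl-2,6-dimethyloxan-2-yl]ethyl}-2,2,4-trimethyl-4-[(triethylsilyl)oxy]cyclohexan-1-ol F2 as a mixture of C1 epimers. Oxidation with Dess–Martin periodinane (NaHCO3, CH2Cl2) converges both epimers on ketone 20, where the route is rejoined.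

Step 4. The bromonium ion forms on both alkene faces without discrimination by the remote C6 centre, and 5-exo closure competes, so much material is lost to isomers. The fallback sets out from 5 and replaces the free bromonium ion by a stereospecific sequence. Shi epoxidation with the L-fructose-derived ketone (the enantiomer of the common D-fructose-derived catalyst, chosen to deliver the (S,S)-epoxide) and KHSO5 (Oxone) under buffered conditions should give 3-{(2S,3S)-3-[(3S)-3-hydroxy-3-methylpent-4-en-1-yl]-2-methyloxiran-2-yl}propanenitrile F3. Opening with bromide at the secondary epoxide carbon with inversion (Li2NiBr4, THF, 0 °C) should give (4S,5R,8S)-5-bromo-4,8-dihydroxy-4,8-dimethyldec-9-enenitrile F4. Ionisation of the tertiary hydroxyl next to bromine (BF3·OEt2, CH2Cl2, −40 °C), assisted by the neighbouring bromine, generates a single bromonium ion, a known way to an enantiopure bromonium ion from an enantiopure bromohydrin. Its 6-endo capture by the tertiary alcohol should then give 6 as one diastereomer, where the route is rejoined.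

Step 14. At the neopentylic axial oxyphosphonium centre, E2 elimination to the cyclohexene or a 1,2-methyl shift may outrun SN2 displacement. The fallback sets out from 21 and separates activation from displacement. The alcohol is converted at low temperature (Tf2O, 2,6-di-tert-butylpyridine, CH2Cl2, −40 °C) into (1S,3R,4S)-3-{2-[(2S,3R,6S)-3-bromo-6-ethenyl-2,6-dimethyloxan-2-yl]ethyl}-2,2,4-trimethyl-4-[(triethylsilyl)oxy]cyclohexyl trifluoromethanesulfonate F5. This is displaced in a second operation by a soluble bromide (LiBr, HMPA/toluene, −20 °C → rt) with inversion to give 22, where the route is rejoined.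

Further compounds

F1 | step 12 | (4S,5R)-7-[(2S,3R,6S)-3-bromo-6-ethenyl-2,6-dimethyloxan-2-yl]-4-methyl-5-(prop-1-en-2-yl)-4-[(triethylsilyl)oxy]heptanal | C=C[C@]1(C)CC[C@@H](Br)[C@](C)(CC[C@H](C(C)=C)[C@@](C)(O[Si](CC)(CC)CC)CCC=O)O1
F2 | step 12 | (3R,4S)-3-{2-[(2S,3R,6S)-3-bromo-6-ethenyl-2,6-dimethyloxan-2-yl]ethyl}-2,2,4-trimethyl-4-[(triethylsilyl)oxy]cyclohexan-1-ol (both C1 epimers) | C=C[C@]1(C)CC[C@@H](Br)[C@](C)(CC[C@@H]2C(C)(C)C(O)CC[C@]2(C)O[Si](CC)(CC)CC)O1
F3 | step 4 | 3-{(2S,3S)-3-[(3S)-3-hydroxy-3-methylpent-4-en-1-yl]-2-methyloxiran-2-yl}propanenitrile | C=C[C@@](C)(O)CC[C@@H]1O[C@@]1(C)CCC#N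
F4 | step 4 | (4S,5R,8S)-5-bromo-4,8-dihydroxy-4,8-dimethyldec-9-enenitrile | C=C[C@@](C)(O)CC[C@@H](Br)[C@@](C)(O)CCC#N
F5 | step 14 | (1S,3R,4S)-3-{2-[(2S,3R,6S)-3-bromo-6-ethenyl-2,6-dimethyloxan-2-yl]ethyl}-2,2,4-trimethyl-4-[(triethylsilyl)oxy]cyclohexyl trifluoromethanesulfonate | C=C[C@]1(C)CC[C@@H](Br)[C@](C)(CC[C@@H]2C(C)(C)[C@@H](OS(=O)(=O)C(F)(F)F)CC[C@]2(C)O[Si](CC)(CC)CC)O1
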